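**Plan**
- The retrosynthesis first removes four MOM ethers. It then cuts, in both terminal rings at once, the C1–C2 bond between the carbonyl carbon next to the CH2-bearing C6 and the acetyl-bearing carbon.
- Enabling feature: C6 of each 2-acetyl-4,4-dimethylcyclohexane-1,3,5-trione ring is tied by one CH2 to a central-ring carbon that has a phenol oxygen beside it. That oxygen, C1, C6 and the CH2 can therefore be held as O1, C2, C3 and C4 of a chroman-2-one fused to the central ring. C5, C4, C3, C2 and the acetyl group then form an open 2,2-dimethyl-3,5-dioxohexanoyl chain on C3.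
- Further cuts are the two C3–acyl bonds (donor: a gem-dimethyl enol lactone), the two lactone rings (formaldehyde and Meldrum's acid), the central CH2 bridge and the aryl–butyryl bonds.
- Forward order: acylate phloroglucinol, bridge two units, close both lactone rings together, protect, acylate both C3 positions, open both lactones while both carbocycles close, deprotect.
- Stereochemistry: the target has no stereocentre. The lactone C3 centres are epimerisable and disappear in the key step.

Key step: step 9

Assumption: the target contains no stereocentre and no hindered axis, so it is a single achiral compound and no step has to control configuration.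
Assumption: in step 3 the lactone is drawn on the phenol para to the butyryl group, the most acidic and non-chelated OH. Closure on the ortho phenol would give a regioisomer that passes through the same steps to the same target, because step 9 returns this oxygen as a free phenol.

**Step 1**
Reactants: 1 phloroglucinol; 2 butyryl chloride
Product: 3 phlorbutyrophenone [1-(2,4,6-trihydroxyphenyl)butan-1-one]
Conditions: AlCl3 (4 equiv), CH2Cl2–MeNO2, 0 → 40 °C; aq HCl
Reagents that add atoms: none
Why: Friedel–Crafts acylation of the threefold-symmetric, very electron-rich ring should stop at the mono-ketone because the chelated acyl group deactivates the ring towards a second acylation.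

**Step 2**
Reactants: 3 phlorbutyrophenone (2.5 equiv); 4 formaldehyde (37% aq, 1 equiv)
Product: 6 methylenebis(phlorbutyrophenone) [two units of 3 joined by CH2 between one free ring carbon of each], via hydroxymethyl ketone 5 (not isolated)
Conditions: 1 M aq KOH, 0 °C → rt; 1 M HCl
Reagents that add atoms: none
Why: Lederer–Manasse hydroxymethylation gives 5, which under the same basic conditions alkylates a second phenolate at carbon, the standard access to methylene-bis(acylphloroglucinols), and keeping formaldehyde limiting with 3 in excess should hold the condensation at the dimer.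

**Step 3**
Reactants: 6 methylenebis(phlorbutyrophenone); 4 formaldehyde (2.4 equiv); 7 Meldrum's acid (2.4 equiv)
Product: 11 bis-lactone tetraphenol [8,8'-methylenebis(6-butanoyl-5,7-dihydroxychroman-2-one)], via methylene Meldrum's acid 8 (not isolated), via bis-Meldrum adduct 9 (not isolated), via bis-lactone diacid 10 (not isolated)
Conditions: 4 + 7, pyridine, rt, 15 min; add 6, rt → 90 °C
Reagents that add atoms: none
Why: Yonemitsu-type three-component condensation, in which Knoevenagel product 8 is captured by the single free aromatic carbon of each ring, the neighbouring phenol opens the dioxanedione with loss of acetone, and the malonic half-ester 10 decarboxylates in hot pyridine, a known route from phloroglucinols to 3,4-dihydrocoumarins.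

**Step 4**
Reactants: 11 bis-lactone tetraphenol
Product: 12 tetra-MOM bis-lactone [8,8'-methylenebis(6-butanoyl-5,7-bis(methoxymethoxy)chroman-2-one)]
Conditions: NaH (4.4 equiv), MOMCl (5 equiv), THF–DMF, 0 °C
Reagents that add atoms: chloromethyl methyl ether (MOMCl), COCCl
Why: Williamson-type O-alkylation of the sodium phenoxides with the hard electrophile MOMCl should also cap the chelated phenols without C-alkylation, and hydride as a non-nucleophilic base leaves the aryl lactones closed.

**Step 5**
Reactants: 13 tert-butyl acetoacetate
Product: 14 tert-butyl 2,2-dimethyl-3-oxobutanoate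
Conditions: MeI (2.5 equiv), K2CO3, acetone, reflux
Reagents that add atoms: iodomethane, CI
Why: Twofold C-alkylation of the active methylene (acetoacetic ester alkylation) installs the quaternary carbon at the outset.

**Step 6**
Reactants: 14 tert-butyl 2,2-dimethyl-3-oxobutanoate
Product: 15 tert-butyl 2,2-dimethyl-3,5-dioxohexanoate
Conditions: LDA, THF, −78 °C; MeC(O)N(OMe)Me, −78 °C → 0 °C; 1 M HCl
Reagents that add atoms: N-methoxy-N-methylacetamide, CC(=O)N(C)OC
Why: The methyl ketone is the only enolisable position, and acylation of its kinetic lithium enolate by the Weinreb amide (crossed Claisen synthesis of a 1,3-diketone) passes through a chelated tetrahedral adduct that prevents over-acylation.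

**Step 7**
Reactants: 15 tert-butyl 2,2-dimethyl-3,5-dioxohexanoate
Product: 17 3,3,6-trimethyl-2H-pyran-2,4(3H)-dione, via diketo acid 16 (not isolated)
Conditions: TFA–TFAA, CH2Cl2, 0 °C → rt
Reagents that add atoms: none
Why: Acidolysis of the tert-butyl ester and TFAA-induced cyclodehydration through the C5 enol oxygen is the standard conversion of 3,5-dioxo esters into pyranones, and the quaternary C3 blocks tautomerisation to a hydroxypyrone, so 17 keeps the reactivity of a vinylogous anhydride.

**Step 8**
Reactants: 12 tetra-MOM bis-lactone; 17 3,3,6-trimethyl-2H-pyran-2,4(3H)-dione (2.3 equiv)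
Product: 18 bis(3-acyl lactone) [8,8'-methylenebis(6-butanoyl-3-(2,2-dimethyl-3,5-dioxohexanoyl)-5,7-bis(methoxymethoxy)chroman-2-one), mixture of C3 epimers]
Conditions: LiHMDS (4.2 equiv), THF, −78 °C; 17, −78 → −45 °C; AcOH, −78 °C
Reagents that add atoms: none
Why: Crossed Claisen condensation in which two equivalents of base per half deprotonate the lactone C3–H and the butyryl α-CH2; the unhindered cyclic ester enolate attacks the lithium-chelated lactone carbonyl of 17 and releases the 1,3-diketone as its enolate, while the encumbered di-ortho-substituted aryl ketone enolate only acts as the internal base that takes up the acidic C3–H of the product.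

**Step 9**
Reactants: 18 bis(3-acyl lactone)
Product: 20 tetra-O-MOM dryocrassin ABBA [MOM on the four phenols ortho to the butyryl groups, the two phenols between the CH2 groups free], via bis-acylketene 19 (not isolated)
Conditions: DBU (4.5 equiv), THF, 0 °C → rt; cold 1 M HCl
Reagents that add atoms: none
Why: DBU removes the C3–H between the lactone and side-chain carbonyls (and the diketone proton), and each enolate expels the central-ring aryloxide, a good nucleofuge because it is para to the butyryl group, in an E1cB step that gives α-oxoketene 19. The carbon between the two carbonyls of the pendant 1,3-diketonate then adds to the ketene carbonyl carbon, so each six-membered ring closes in a 6-exo-dig mode (6-exo-trig if the diketonate attacks the still closed lactone) and the bond between the acetyl-bearing carbon and the former lactone carbonyl is formed twice. The closest known reaction types are the Claisen (Dieckmann-type) cyclisation of 3,5,7-triketo esters to 2-acylcyclohexanetriones and acylphloroglucinols, the E1cB cleavage of aryl acetoacetates and the carbon capture of acylketenes released from dioxinones. C- over O-acylation is required and should be secured thermodynamically: the O-acylated enol lactone is a vinylogous anhydride that still carries the acidic C–H and reverts to 19, whereas the C-acylated triketone is withdrawn as its strongly stabilised enolate. Retro-Claisen cleavage at the non-enolisable CMe2-flanked diketone should be avoided because no external O-nucleophile is present, and the MOM ethers keep the other phenols un-ionised, so the leaving group stays good and the methylene bridges should not exchange. No stereocentre is created, and the C3 epimers of 18 converge on one product.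

**Step 10**
Reactants: 20 tetra-O-MOM dryocrassin ABBA
Product: 21 dryocrassin ABBA
Conditions: 2 M aq HCl, THF, 40 °C
Reagents that add atoms: none
Why: Acid-catalysed acetal hydrolysis should be easy because all four MOM ethers sit ortho to an aryl ketone, and every nucleophilic ring carbon of 21 is substituted, so the formaldehyde released finds no position to attack.

**Compound list**
1 | phloroglucinol | Oc1cc(O)cc(O)c1 | starting material
2 | butyryl chloride | CCCC(Cl)=O | starting material
3 | phlorbutyrophenone, 1-(2,4,6-trihydroxyphenyl)butan-1-one | CCCC(=O)c1c(O)cc(O)cc1O | intermediate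
4 | formaldehyde | C=O | starting material
5 | 1-[2,4,6-trihydroxy-3-(hydroxymethyl)phenyl]butan-1-one (not isolated) | CCCC(=O)c1c(O)cc(O)c(CO)c1O | intermediate
6 | methylenebis(phlorbutyrophenone), 1,1'-[methylenebis(2,4,6-trihydroxy-3,1-phenylene)]dibutan-1-one | CCCC(=O)c1c(O)cc(O)c(Cc2c(O)cc(O)c(C(=O)CCC)c2O)c1O | intermediate
7 | Meldrum's acid | CC1(C)OC(=O)CC(=O)O1 | starting material
8 | 5-methylene Meldrum's acid (not isolated) | C=C1C(=O)OC(C)(C)OC1=O | intermediate
9 | bis-Meldrum adduct, 6 with a (2,2-dimethyl-4,6-dioxo-1,3-dioxan-5-yl)methyl group on each remaining ring carbon (not isolated) | CCCC(=O)c1c(O)c(CC2C(=O)OC(C)(C)OC2=O)c(O)c(Cc2c(O)c(CC3C(=O)OC(C)(C)OC3=O)c(O)c(C(=O)CCC)c2O)c1O | intermediate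
10 | 8,8'-methylenebis(6-butanoyl-5,7-dihydroxy-2-oxochromane-3-carboxylic acid), C3 epimers (not isolated) | CCCC(=O)c1c(O)c2CC(C(=O)O)C(=O)Oc2c(Cc3c(O)c(C(=O)CCC)c(O)c4CC(C(=O)O)C(=O)Oc34)c1O | intermediate
11 | 8,8'-methylenebis(6-butanoyl-5,7-dihydroxychroman-2-one) | CCCC(=O)c1c(O)c2CCC(=O)Oc2c(Cc3c(O)c(C(=O)CCC)c(O)c4CCC(=O)Oc34)c1O | intermediate
12 | 8,8'-methylenebis(6-butanoyl-5,7-bis(methoxymethoxy)chroman-2-one) | CCCC(=O)c1c(OCOC)c2CCC(=O)Oc2c(Cc3c(OCOC)c(C(=O)CCC)c(OCOC)c4CCC(=O)Oc34)c1OCOC | intermediate
13 | tert-butyl acetoacetate | CC(=O)CC(=O)OC(C)(C)C | starting material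
14 | tert-butyl 2,2-dimethyl-3-oxobutanoate | CC(=O)C(C)(C)C(=O)OC(C)(C)C | intermediate
15 | tert-butyl 2,2-dimethyl-3,5-dioxohexanoate | CC(=O)CC(=O)C(C)(C)C(=O)OC(C)(C)C | intermediate
16 | 2,2-dimethyl-3,5-dioxohexanoic acid (not isolated) | CC(=O)CC(=O)C(C)(C)C(=O)O | intermediate
17 | 3,3,6-trimethyl-2H-pyran-2,4(3H)-dione | CC1=CC(=O)C(C)(C)C(=O)O1 | intermediate
18 | 8,8'-methylenebis(6-butanoyl-3-(2,2-dimethyl-3,5-dioxohexanoyl)-5,7-bis(methoxymethoxy)chroman-2-one), C3 epimers | CCCC(=O)c1c(OCOC)c2CC(C(=O)C(C)(C)C(=O)CC(C)=O)C(=O)Oc2c(Cc3c(OCOC)c(C(=O)CCC)c(OCOC)c4CC(C(=O)C(C)(C)C(=O)CC(C)=O)C(=O)Oc34)c1OCOC | intermediate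
19 | ring-opened bis(α-oxoketene) of 18 (not isolated) | CCCC(=O)c1c(OCOC)c(CC(=C=O)C(=O)C(C)(C)C(=O)CC(C)=O)c(O)c(Cc2c(O)c(CC(=C=O)C(=O)C(C)(C)C(=O)CC(C)=O)c(OCOC)c(C(=O)CCC)c2OCOC)c1OCOC | intermediate
20 | tetra-O-MOM dryocrassin ABBA | CCCC(=O)c1c(OCOC)c(CC2=C(O)C(C)(C)C(=O)C(C(C)=O)=C2O)c(O)c(Cc2c(O)c(CC3=C(O)C(C)(C)C(=O)C(C(C)=O)=C3O)c(OCOC)c(C(=O)CCC)c2OCOC)c1OCOC | intermediate
21 | dryocrassin ABBA (achiral) | CCCC(=O)c1c(O)c(CC2=C(O)C(C)(C)C(=O)C(C(C)=O)=C2O)c(O)c(Cc2c(O)c(CC3=C(O)C(C)(C)C(=O)C(C(C)=O)=C3O)c(O)c(C(=O)CCC)c2O)c1O | target

**Step count**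
Total step count: 10. Longest linear sequence: 7 steps (steps 1–4 and 8–10). The acyl donor branch (steps 5–7) joins at step 8.

**Steps most likely to fail**

Step 8. Several processes may compete:
- proton transfer from the C6-methyl group of 17 to the enolates
- acylation at the butyryl enolate
- addition at C6 of 17 instead of the lactone carbonyl
- ketene extrusion from the aryl lactone enolate followed by self-condensation

The fallback replaces hard enolisation by a malonate-type activating group. It sets out from 6 and comes back at 21. The annulation is run without the hot pyridine stage (cat. Et3N, MeCN, rt → 50 °C), so that diacid 10 is isolated with its carboxyl groups in place. TBSOTf/2,6-lutidine gives the hexasilyl derivative F1, whose two silyl esters are hydrolysed (AcOH–THF–H2O) to the tetra-TBS diacid F2. F2 is a cyclic malonic half-ester, so MgCl2/Et3N in MeCN should enolise only this position and leave the butyryl ketone untouched. The magnesium enolate is acylated by 17 and loses CO2 (decarboxylative Claisen condensation of malonic half-esters) to give the silyl-protected precursor F3. DBU as in step 9 should give the tetra-TBS tetramer F4, and 3HF·Et3N in THF removes the silyl groups to reach 21.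

Step 9. The closure may stall at the O-acylated enol lactone, the gem-dimethyl diketone may fragment by retro-Claisen cleavage, or base may trigger retro-Michael exchange of the methylene bridges once the phenoxide is free. The fallback gives up the lactone storage and joins finished rings. It sets out from 6 and comes back at 21. Commercial 2,4,6-trihydroxyacetophenone is C,C-dimethylated (MeI, NaOMe, MeOH) to acetylfilicinic acid F5, and Eschenmoser's salt converts this into the filicinic Mannich base F6. Warming F6 (2 equiv) with 6 in dioxane releases dimethylamine and a methylidene trione. The two free aromatic carbons of 6 capture this trione, which is the classical way to link filicinic acids and phloroglucinols through CH2.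

Step 3. Free formaldehyde may bridge 6 to oligomers, Meldrum's acid may be tied up as its 2:1 formaldehyde adduct, or the second annulation may remain incomplete. The fallback separates the two C–C bond formations. It sets out from 6 and comes back at 11. Exhaustive aminomethylation with Eschenmoser's salt (CH2Cl2, rt) gives the bis-Mannich base F7, which has no free aromatic position left. Heating F7 with 7 in dioxane expels dimethylamine to give o-quinone methides. These take up Meldrum's acid by Michael addition to give 9, which lactonises and decarboxylates through 10 to 11.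

**Further compounds**
F1 | step 8 | hexasilyl derivative of 10 (four aryl TBS ethers, two TBS esters) | CCCC(=O)c1c(O[Si](C)(C)C(C)(C)C)c2CC(C(=O)O[Si](C)(C)C(C)(C)C)C(=O)Oc2c(Cc3c(O[Si](C)(C)C(C)(C)C)c(C(=O)CCC)c(O[Si](C)(C)C(C)(C)C)c4CC(C(=O)O[Si](C)(C)C(C)(C)C)C(=O)Oc34)c1O[Si](C)(C)C(C)(C)C
F2 | step 8 | tetra-TBS diacid, 8,8'-methylenebis(6-butanoyl-5,7-bis(tert-butyldimethylsilyloxy)-2-oxochromane-3-carboxylic acid) | CCCC(=O)c1c(O[Si](C)(C)C(C)(C)C)c2CC(C(=O)O)C(=O)Oc2c(Cc3c(O[Si](C)(C)C(C)(C)C)c(C(=O)CCC)c(O[Si](C)(C)C(C)(C)C)c4CC(C(=O)O)C(=O)Oc34)c1O[Si](C)(C)C(C)(C)C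
F3 | step 8 | silyl-protected precursor, TBS analogue of 18 | CCCC(=O)c1c(O[Si](C)(C)C(C)(C)C)c2CC(C(=O)C(C)(C)C(=O)CC(C)=O)C(=O)Oc2c(Cc3c(O[Si](C)(C)C(C)(C)C)c(C(=O)CCC)c(O[Si](C)(C)C(C)(C)C)c4CC(C(=O)C(C)(C)C(=O)CC(C)=O)C(=O)Oc34)c1O[Si](C)(C)C(C)(C)C
F4 | step 8 | tetra-TBS tetramer, TBS analogue of 20 | CCCC(=O)c1c(O[Si](C)(C)C(C)(C)C)c(CC2=C(O)C(C)(C)C(=O)C(C(C)=O)=C2O)c(O)c(Cc2c(O)c(CC3=C(O)C(C)(C)C(=O)C(C(C)=O)=C3O)c(O[Si](C)(C)C(C)(C)C)c(C(=O)CCC)c2O[Si](C)(C)C(C)(C)C)c1O[Si](C)(C)C(C)(C)C
F5 | step 9 | acetylfilicinic acid, 2-acetyl-3,5-dihydroxy-4,4-dimethylcyclohexa-2,5-dien-1-one | CC(=O)C1=C(O)C=C(O)C(C)(C)C1=O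
F6 | step 9 | filicinic Mannich base, 2-acetyl-6-[(dimethylamino)methyl]-3,5-dihydroxy-4,4-dimethylcyclohexa-2,5-dien-1-one | CC(=O)C1=C(O)C(CN(C)C)=C(O)C(C)(C)C1=O
F7 | step 3 | bis-Mannich base, 6 with a (dimethylamino)methyl group on each remaining ring carbon | CCCC(=O)c1c(O)c(CN(C)C)c(O)c(Cc2c(O)c(CN(C)C)c(O)c(C(=O)CCC)c2O)c1O
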